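The readings come from a simulation with constants of no real substance; the scatter is artificial.

The constants of this flask are hidden, so the reckoning has to start from two runs and a list of suspect steps.

| setting | ash | cedar | flask |
|---|---|---|---|
| substrate | 1 M | 0.50 M | 1.0 M |
| gas | 69 mM (held) | 69 mM (held) | 69 mM (held) |
| remark | the very flask that is asked about, followed so far | run made earlier |  |
| time |  |  | 30 h |

| run | time / h | target / % | substrate / % |
|---|---|---|---|
| ash | 0.333 | 0 | 71 |
| ash | 1.00 | 4 | 45 |
| ash | 1.50 | 5 | 37 |
| ash | 2.50 | 6 | 36 |
| ash | 4.00 | 8 | 36 |
| ash | 5.00 | 14 | 30 |
| ash | 6.00 | 17 | 28 |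
| cedar | 1.00 | 7 | 43 |
| cedar | 1.33 | 6 | 37 |
| cedar | 2.00 | 11 | 36 |
| cedar | 3.00 | 20 | 34 |
| cedar | 5.00 | 32 | 25 |
| cedar | 8.00 | 45 | 21 |
| cedar | 12.0 | 68 | 11 |

(readings scatter by 2 percentage points)

* how much target there is at 30 h, in percent of the substrate charged
* concentration of reagent in solution at 30 h, in percent of saturation

- at the start none of reagent is dissolved
- the earlier runs were read with a standard deviation of 2 percentage points
- on the list of suspects stand: gas <-> reagent; substrate <-> reactive form; reagent + reactive form -> target; target <-> isomer of the product

*What stays nearly constant in these runs?* Not the percentage of target, but the target made per hour as a concentration. The last cedar reading gives 28.3 mM h⁻¹, and the last ash reading gives 28.3 mM h⁻¹. I call this the supply rate: c_target divided by the time, read from readings that carry their scatter.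

*Why freeze it?* The ash charge is twice the cedar charge, yet the two rates match. So I take the transfer of gas to reagent as the rate-limiting step.

*What does that give for this flask, the ash run carried on?* At 30 h, c_target is the supply rate times the time, which is 85.0 % of the charge.

*Where is that weak?* It assumes the rate holds as the material thins out. In this flask, 150 mM would remain as something other than target, a little less than the 160 mM at the last cedar reading, where the rate still stood. The reckoning therefore sits just beyond the tested range, and a slackening of the rate there lowers c_target, so I expect any error to make this figure too high.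

*And c_reagent?* No reading shows it. I expect a small share of saturation and give no number.

The forecast says 81 % and 10 %, holding that “reagent is consumed as it arrives”.

The flask gives 82.9 % of target and 5.81 % of saturation.

    gas ⇌ reagent, rate k1*(csat - [reagent]) (kL = 1.20 × 10⁻⁴ s⁻¹)
    substrate ⇌ reactive form (K = 1.60, k = 3.70 × 10⁻⁴ s⁻¹)
    reagent + reactive form → target (k = 0.0260 M⁻¹ s⁻¹)
    target ⇌ isomer of the product (K = 3.30, k = 9.80 × 10⁻⁷ s⁻¹)

At 30.0 h in this flask, the half-life of reagent by its reaction with reactive form is 0.10 h, far shorter than the run. Reagent is made 1.03 times as fast as it is used, and c_reagent stands at 0.00401 M. My reckoning lies 2.1 percentage points above the result. For the neighbour flask charged with 1.7 M, the same supply rate gives 49.9 % of its charge at 30 h, and the computed result is 49.6 %.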